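**Retrosynthetic overview**
- Feature: in the lactone ring O1–C2–C3–C4–C4a–C8a, C4 is a methine that is benzylic twice over (C4a and the phenyl ipso carbon) and is bonded to the C3 methylene. Cutting C3–C4 leaves a prochiral ArCH2Ph group ortho to the aryl ester oxygen O1.
- Target ⇒ (unmask O5/O7; C8–prenyl by Stille coupling) ⇒ (R)-8-bromo-5,7-bis(MOM) lactone ⇒ (C3–C4 by rhodium-carbene insertion into one of two enantiotopic C–H bonds) ⇒ hexasubstituted aryl diazoacetate.
- Diazoacetate ⇒ bromoacetate ⇒ 3-benzyl-5-bromo-4-hydroxy-2,6-bis(MOM)benzophenone ⇒ 2,4,6-trihydroxybenzophenone + benzyl alcohol (Friedel–Crafts). O4 is held as a TIPS ether while O2/O6 are protected.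
- Ring order: the three benzene rings are bought. The lactone is the only ring made, in step 8, together with the only stereocentre.
- O5/O7 travel as MOM ethers. One benzoyl carbonyl can assist Lewis-acid cleavage of only one methyl ether, and the force needed for the second would close O7 onto the prenyl group. The last unmasking must also leave the lactone shut, because an opened chain could reclose on O5.

Key step: step 8

Assumption: the sense of induction of a dirhodium carboxamidate in a δ-lactone closure cannot be carried over from γ-lactone cases, so the route is written with Rh2(4S-MPPIM)4; the configuration of the bromolactone is to be checked by X-ray anomalous dispersion (bromine), and if the pro-S hydrogen proves to be taken, the mirror-image catalyst Rh2(4R-MPPIM)4 (ligand from D-asparagine) is used in the same step.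

**Step 1**
Reactants: 1 2,4,6-trihydroxybenzophenone; 2 benzyl alcohol
Product: 3 3-benzyl-2,4,6-trihydroxybenzophenone
Conditions: TfOH (10 mol %), (CF3)2CHOH, 50 °C; 1 in 1.5-fold excess
Reagents that add atoms: benzyl alcohol (2), OCc1ccccc1
Why: Friedel–Crafts benzylation: acid and the strongly ionising solvent turn benzyl alcohol into a benzyl cation equivalent, which should be taken by one of the two equivalent CH positions of the phloroglucinol ring (each ortho/para to three hydroxyls) rather than by either unactivated phenyl ring, and the excess of 1 limits a second benzylation.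

**Step 2**
Reactants: 3 3-benzyl-2,4,6-trihydroxybenzophenone
Product: 4 3-benzyl-2,6-dihydroxy-4-(triisopropylsilyloxy)benzophenone
Conditions: TIPSCl (1.05 equiv), imidazole, DMF, 0 °C to rt
Reagents that add atoms: chlorotriisopropylsilane, CC(C)[Si](Cl)(C(C)C)C(C)C
Why: Chemoselective phenol silylation: O4 is the only hydroxyl not hydrogen-bonded to the benzoyl carbonyl and is the most acidic, so one equivalent of the bulky chlorosilane should react there and leave O2 and O6 free.

**Step 3**
Reactants: 4 3-benzyl-2,6-dihydroxy-4-(triisopropylsilyloxy)benzophenone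
Product: 5 3-benzyl-2,6-bis(methoxymethoxy)-4-(triisopropylsilyloxy)benzophenone
Conditions: NaH, MOMCl, DMF, 0 °C to rt
Reagents that add atoms: chloromethyl methyl ether, COCCl
Why: Williamson-type O-alkylation: sodium hydride breaks both chelates, the hard electrophile alkylates the two phenoxides on oxygen, and the hindered TIPS ether and the non-enolisable ketone are inert to these conditions.

**Step 4**
Reactants: 5 3-benzyl-2,6-bis(methoxymethoxy)-4-(triisopropylsilyloxy)benzophenone
Product: 6 3-benzyl-4-hydroxy-2,6-bis(methoxymethoxy)benzophenone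
Conditions: TBAF, AcOH, THF, 0 °C
Reagents that add atoms: none
Why: Fluoride-induced desilylation driven by the Si–F bond: the acetic acid buffer protonates the para-acyl phenoxide as it leaves, and the acetal ethers and the ketone are untouched.

**Step 5**
Reactants: 6 3-benzyl-4-hydroxy-2,6-bis(methoxymethoxy)benzophenone
Product: 7 3-benzyl-5-bromo-4-hydroxy-2,6-bis(methoxymethoxy)benzophenone
Conditions: NBS (1.0 equiv), MeCN, 0 °C, dark
Reagents that add atoms: N-bromosuccinimide, O=C1CCC(=O)N1Br
Why: Electrophilic aromatic bromination: the single CH left on the oxygenated ring lies ortho to the free hydroxyl and between two oxygens, so one equivalent of NBS in the dark should brominate only there and not at the benzylic methylene.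

**Step 6**
Reactants: 7 3-benzyl-5-bromo-4-hydroxy-2,6-bis(methoxymethoxy)benzophenone; 8 bromoacetyl bromide
Product: 9 4-benzoyl-2-benzyl-6-bromo-3,5-bis(methoxymethoxy)phenyl bromoacetate
Conditions: BrCH2COBr, NaHCO3, MeCN, 0 °C to rt
Reagents that add atoms: bromoacetyl bromide (8), O=C(Br)CBr
Why: O-acylation of a phenol by an acyl bromide: the acidic, doubly ortho-substituted phenol is deprotonated by hydrogencarbonate and attacks the acyl bromide end far faster than the alkyl bromide end, under conditions too mild to touch the MOM ethers.

**Step 7**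
Reactants: 9 4-benzoyl-2-benzyl-6-bromo-3,5-bis(methoxymethoxy)phenyl bromoacetate; 10 N,N′-ditosylhydrazine
Product: 12 4-benzoyl-2-benzyl-6-bromo-3,5-bis(methoxymethoxy)phenyl diazoacetate, via N-alkylated ditosylhydrazine 11 (not isolated)
Conditions: TsNHNHTs, DBU, THF, 0 °C
Reagents that add atoms: N,N′-ditosylhydrazine (10), Cc1ccc(cc1)S(=O)(=O)NNS(=O)(=O)c1ccc(C)cc1
Why: Bromoacetate-to-diazoacetate conversion: the ditosylhydrazine anion displaces bromide (SN2) to give 11, two base-induced eliminations of p-toluenesulfinate (Bamford–Stevens type) then leave the diazo group, and the benzyl and bromine substituents flanking O1 shield the aryl ester carbonyl from DBU and the nitrogen nucleophile.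

**Step 8**
Reactants: 12 4-benzoyl-2-benzyl-6-bromo-3,5-bis(methoxymethoxy)phenyl diazoacetate
Product: 14 (R)-6-benzoyl-8-bromo-5,7-bis(methoxymethoxy)-4-phenylchroman-2-one, via rhodium carbene 13 (not isolated)
Conditions: Rh2(4S-MPPIM)4 (2 mol %), CH2Cl2, reflux, slow addition of 12 (syringe pump, 10 h)
Reagents that add atoms: none
Why: Proposed new method: the diazo carbon of 12 binds to an axial rhodium site and expels N2, and the carbene 13 so formed, electrophilic at C3, engages one benzylic C–H σ bond side-on, hydrogen shifting to C3 slightly ahead of C3–C4 bond formation in a single three-centre event with retention at carbon. The closest known reaction type is the enantioselective intramolecular C–H insertion of alkyl diazoacetates to γ-butyrolactones under chiral dirhodium carboxamidates, which already tells apart the two hydrogens of a methylene group; an aryl ester tether and a δ-lactone closure are what is new. The ring O1–C2–C3–C4–C4a–C8a closes by 1,6-insertion through a six-membered cyclic transition state reached from the E rotamer of the ester, and no smaller ring is possible since C4a and C8, the atoms in 1,5-relation to C3, bear no hydrogen. C4 is set by the catalyst only: the ester arms of the four imidazolidinone ligands wall off all but one quadrant around the carbene, the bulky hexasubstituted aryl group has to occupy it, and then only one benzylic hydrogen can point at C3; the pro-R hydrogen must be the one replaced, because C3 takes over its place and its CIP rank (C4a > phenyl > C3 > H). The step needs C–H insertion ahead of Buchner cycloaddition to the pendant phenyl ring, carbene dimerisation, attack on C8 and ylide formation: carboxamidate ligands tame the carbene and favour insertion over aromatic cycloaddition, which would moreover need a seven- or eight-membered approach, slow addition keeps the diazo concentration low, bromine occupies C8, and the benzoyl oxygen, para to O1, is out of reach. Flanked by benzyl and bromine, the acyloxy group must stand roughly perpendicular to the arene, which brings C3 above the methylene, and O5 and O7 (ortho and para to C4a) feed electron density into the breaking C–H bond while the benzoyl group, meta to C4a, does not drain it.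

**Step 9**
Reactants: 14 (R)-6-benzoyl-8-bromo-5,7-bis(methoxymethoxy)-4-phenylchroman-2-one; 15 tributyl(3-methylbut-2-enyl)stannane
Product: 16 (R)-6-benzoyl-5,7-bis(methoxymethoxy)-8-(3-methylbut-2-enyl)-4-phenylchroman-2-one
Conditions: Pd(Pt-Bu3)2 (10 mol %), CsF, 1,4-dioxane, 80 °C
Reagents that add atoms: tributyl(3-methylbut-2-enyl)stannane (15), CC(C)=CC[Sn](CCCC)(CCCC)CCCC
Why: Stille coupling: the electron-rich bulky phosphine drives oxidative addition into the hindered C8–Br bond, fluoride speeds prenyl transfer from tin, and reductive elimination at the primary terminus is favoured because a quaternary carbon next to the doubly ortho-substituted ring would be too crowded; C4 has no acidic hydrogen under these conditions and, with O5 still masked, any transient opening of the lactone can only reclose on O1.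

**Step 10**
Reactants: 16 (R)-6-benzoyl-5,7-bis(methoxymethoxy)-8-(3-methylbut-2-enyl)-4-phenylchroman-2-one
Product: 18 (R)-6-benzoyl-5,7-dihydroxy-8-(3-methylbut-2-enyl)-4-phenylchroman-2-one (CNP0313865.1), via bis(trimethylsilyl) ether 17 (not isolated)
Conditions: TMSOTf, 2,2′-bipyridyl, MeCN, 0 °C to rt; then H2O, rt
Reagents that add atoms: none
Why: Silyl triflate/bipyridyl cleavage of aromatic MOM ethers: the buffered silyl Lewis acid exchanges each acetal for a trimethylsilyl ether (17) without free protic acid, and water then hydrolyses the very labile ortho-acyl aryl silyl ethers near neutral pH, so the prenyl double bond is not protonated, the lactone stays closed on O1 and C4 is untouched.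

**Compound list**
1 | 2,4,6-trihydroxybenzophenone | O=C(c1ccccc1)c1c(O)cc(O)cc1O | starting material
2 | benzyl alcohol | OCc1ccccc1 | starting material
3 | 3-benzyl-2,4,6-trihydroxybenzophenone | O=C(c1ccccc1)c1c(O)cc(O)c(Cc2ccccc2)c1O | intermediate
4 | 3-benzyl-2,6-dihydroxy-4-(triisopropylsilyloxy)benzophenone | O=C(c1ccccc1)c1c(O)cc(O[Si](C(C)C)(C(C)C)C(C)C)c(Cc2ccccc2)c1O | intermediate
5 | 3-benzyl-2,6-bis(methoxymethoxy)-4-(triisopropylsilyloxy)benzophenone | O=C(c1ccccc1)c1c(OCOC)cc(O[Si](C(C)C)(C(C)C)C(C)C)c(Cc2ccccc2)c1OCOC | intermediate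
6 | 3-benzyl-4-hydroxy-2,6-bis(methoxymethoxy)benzophenone | O=C(c1ccccc1)c1c(OCOC)cc(O)c(Cc2ccccc2)c1OCOC | intermediate
7 | 3-benzyl-5-bromo-4-hydroxy-2,6-bis(methoxymethoxy)benzophenone | O=C(c1ccccc1)c1c(OCOC)c(Br)c(O)c(Cc2ccccc2)c1OCOC | intermediate
8 | bromoacetyl bromide | O=C(Br)CBr | starting material
9 | 4-benzoyl-2-benzyl-6-bromo-3,5-bis(methoxymethoxy)phenyl bromoacetate | O=C(CBr)Oc1c(Br)c(OCOC)c(C(=O)c2ccccc2)c(OCOC)c1Cc1ccccc1 | intermediate
10 | N,N′-ditosylhydrazine | Cc1ccc(cc1)S(=O)(=O)NNS(=O)(=O)c1ccc(C)cc1 | starting material
11 | 4-benzoyl-2-benzyl-6-bromo-3,5-bis(methoxymethoxy)phenyl (1,2-ditosylhydrazinyl)acetate | Cc1ccc(cc1)S(=O)(=O)NN(CC(=O)Oc1c(Br)c(OCOC)c(C(=O)c2ccccc2)c(OCOC)c1Cc1ccccc1)S(=O)(=O)c1ccc(C)cc1 | intermediate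
12 | 4-benzoyl-2-benzyl-6-bromo-3,5-bis(methoxymethoxy)phenyl diazoacetate | [N-]=[N+]=CC(=O)Oc1c(Br)c(OCOC)c(C(=O)c2ccccc2)c(OCOC)c1Cc1ccccc1 | intermediate
13 | rhodium carbene from 12 (second rhodium and ligands omitted) | [Rh]=CC(=O)Oc1c(Br)c(OCOC)c(C(=O)c2ccccc2)c(OCOC)c1Cc1ccccc1 | intermediate
14 | (R)-6-benzoyl-8-bromo-5,7-bis(methoxymethoxy)-4-phenylchroman-2-one | Brc1c(OCOC)c(C(=O)c3ccccc3)c(OCOC)c2c1OC(=O)C[C@@H]2c1ccccc1 | intermediate
15 | tributyl(3-methylbut-2-enyl)stannane | CC(C)=CC[Sn](CCCC)(CCCC)CCCC | starting material
16 | (R)-6-benzoyl-5,7-bis(methoxymethoxy)-8-(3-methylbut-2-enyl)-4-phenylchroman-2-one | CC(C)=CCc1c(OCOC)c(C(=O)c2ccccc2)c(OCOC)c2c1OC(=O)C[C@@H]2c1ccccc1 | intermediate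
17 | (R)-6-benzoyl-8-(3-methylbut-2-enyl)-4-phenyl-5,7-bis(trimethylsilyloxy)chroman-2-one | CC(C)=CCc1c(O[Si](C)(C)C)c(C(=O)c2ccccc2)c(O[Si](C)(C)C)c2c1OC(=O)C[C@@H]2c1ccccc1 | intermediate
18 | (R)-6-benzoyl-5,7-dihydroxy-8-(3-methylbut-2-enyl)-4-phenylchroman-2-one | CC(C)=CCc1c(O)c(C(=O)c2ccccc2)c(O)c2c1OC(=O)C[C@@H]2c1ccccc1 | target

**Step count**
Total step count: 10. Longest linear sequence: 10 (from 1).

**Steps most likely to fail**

1. Step 8.
   - What may go wrong: the carbene may be lost to cycloaddition on the pendant phenyl ring or to dimerisation. The ester may stay in its Z rotamer, so that closure is slow. Hydride transfer may run ahead to a long-lived diarylmethyl cation/rhodium enolate pair, which would erode the distinction between the two hydrogens.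
   - Fallback (known chemistry), from 7 back to 14: oxidation of the o-benzylphenol 7 with silver(I) oxide in CH2Cl2 would give the ortho-quinone methide (6Z)-4-benzoyl-6-benzylidene-2-bromo-3,5-bis(methoxymethoxy)cyclohexa-2,4-dien-1-one F1. A cinchona-derived bifunctional squaramide (quinine or quinidine series chosen for the R sense) would then steer the conjugate addition of Meldrum's acid to the benzylidene carbon. This would give 5-[(R)-(3-benzoyl-5-bromo-6-hydroxy-2,4-bis(methoxymethoxy)phenyl)(phenyl)methyl]-2,2-dimethyl-1,3-dioxane-4,6-dione F2. On warming in toluene the rearomatised phenol oxygen attacks a ring carbonyl with loss of acetone to give (3R,4R)-6-benzoyl-8-bromo-5,7-bis(methoxymethoxy)-2-oxo-4-phenylchroman-3-carboxylic acid F3, which decarboxylates to 14.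

2. Step 9.
   - What may go wrong: oxidative addition may be slow at a C–Br bond flanked by two oxygen substituents, with reductive loss of bromine competing. Coupling may also occur through the tertiary terminus of the prenyl–palladium unit.
   - Fallback, from 14 back to 16: the side chain is built in two stages. Stille coupling with the smaller, regiochemically unambiguous allyltributylstannane (Pd(PPh3)4, toluene, 100 °C) would give (R)-8-allyl-6-benzoyl-5,7-bis(methoxymethoxy)-4-phenylchroman-2-one F4. Olefin cross-metathesis with excess 2-methylbut-2-ene and a second-generation ruthenium benzylidene catalyst (CH2Cl2, 40 °C) would then give 16.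

3. Step 10.
   - What may go wrong: the freed O7 hydroxyl may close onto the prenyl double bond under Lewis-acid activation. The lactone may open in the aqueous stage and reclose on O5.
   - Fallback, from 14 to 18: the order of the last two operations is reversed, so that the alkene never meets the silyl triflate. The same acetal cleavage on 14 would give (R)-6-benzoyl-8-bromo-5,7-dihydroxy-4-phenylchroman-2-one F5. A neutral, base- and fluoride-free Stille coupling with excess 15 (Pd(PPh3)4, DMF, 90 °C), which tolerates free phenols, would then give 18 directly.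

**Further compounds**
F1 | step 8 | (6Z)-4-benzoyl-6-benzylidene-2-bromo-3,5-bis(methoxymethoxy)cyclohexa-2,4-dien-1-one | O=C1C(Br)=C(OCOC)C(C(=O)c2ccccc2)=C(OCOC)/C1=C/c1ccccc1
F2 | step 8 | 5-[(R)-(3-benzoyl-5-bromo-6-hydroxy-2,4-bis(methoxymethoxy)phenyl)(phenyl)methyl]-2,2-dimethyl-1,3-dioxane-4,6-dione | O=C1OC(C)(C)OC(=O)C1[C@@H](c1c(O)c(Br)c(OCOC)c(C(=O)c2ccccc2)c1OCOC)c1ccccc1
F3 | step 8 | (3R,4R)-6-benzoyl-8-bromo-5,7-bis(methoxymethoxy)-2-oxo-4-phenylchroman-3-carboxylic acid | O=C1Oc2c(Br)c(OCOC)c(C(=O)c3ccccc3)c(OCOC)c2[C@@H](c2ccccc2)[C@@H]1C(=O)O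
F4 | step 9 | (R)-8-allyl-6-benzoyl-5,7-bis(methoxymethoxy)-4-phenylchroman-2-one | C=CCc1c(OCOC)c(C(=O)c2ccccc2)c(OCOC)c2c1OC(=O)C[C@@H]2c1ccccc1
F5 | step 10 | (R)-6-benzoyl-8-bromo-5,7-dihydroxy-4-phenylchroman-2-one | Brc1c(O)c(C(=O)c3ccccc3)c(O)c2c1OC(=O)C[C@@H]2c1ccccc1
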